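The constants below, turned into times at the charged amounts of birch, give J a half-life of 8.9 h by the step to J.G. J.G has 13 h by the step to G.J.G and 20 h by the forward step to Q, and G.J.G has 64 h by the step to E. Each of these birch times is longer than the 5.0 h of the run, so birch is read early.

    J + G → J.G (k1 = 0.0013 M⁻¹ min⁻¹)
    G + J.G → G.J.G (k2 = 8.9 × 10⁻⁴ M⁻¹ min⁻¹)
    G + G.J.G → E (k3 = 1.8 × 10⁻⁴ M⁻¹ min⁻¹)
    J.G ⇌ Q (K4 = 19, k4 = 5.7 × 10⁻⁴ min⁻¹)

| setting | birch | alder | maple |
|---|---|---|---|
| J | 0.50 M | 0.50 M | 0.50 M |
| G | 1.00 M | 1.50 M | 2.20 M |
| time | 5.0 h | 5.0 h | 5.0 h |

* which of these there is most of at the end, counted by the J in it, birch (J.G / Q / G.J.G / J)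
* which of these there is most of at the end, counted by the J in it, alder (J.G / Q / G.J.G / J)
* which of these there is most of at the end, counted by the J in it, maple (J.G / Q / G.J.G / J)
* amount of the one of these that there is most of at the end, in percent of the J charged, birch
* amount of the one of these that there is most of at the end, in percent of the J charged, alder
* amount of the one of these that there is most of at the end, in percent of the J charged, maple

J falls pseudo-first-order at whatever level G holds. A first pass in birch, with G kept as charged, loses 32.3% of J. Counting one G per J lost, the middle level of G is then 91.9% of its charge. The constant of the step from J, times that middle level of G, times the time, is the exposure of J, and the fraction of J left is exp(−exposure). My reckoning gives an exposure of 0.359 in birch, 0.542 in alder and 0.802 in maple, so J left stands at 69.9%, 58.2% and 44.9%.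

In birch and alder that J outweighs the rest of the charge taken together . Maple needs a second look. There J goes at 0.160 h⁻¹, and J.G goes at 0.144 h⁻¹, counting its two forward steps. Where these two rates are equal, J.G over J equals the exposure itself, so maple should hold J.G near 36.0%, under its J since. My answer is J in each flask.

Birch has a near twin, the recipe of maple with G cut to 0.88 M. J and the time are the same, and the exposure scales nearly with G, so the twin should sit below birch by about the ratio of the G charges, 0.880, and keep more J.

The forecast names J in each flask, at 70.2%, 58.9% and 45.7%, a little above mine by 0.80 percentage points in maple, on the ground that “unreacted J remains the largest species in all three runs”.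

The flasks end with J at 70.1% in birch, 58.6% in alder and 45.6% in maple, the largest in each . Maple's J.G over J reads 0.816 against an exposure of 0.802. J and J.G in maple hold the same at 1.24 times the run's time, where the exposure, scaled with time, is 0.994. The twin at 0.88 M of G reckons the same way to an exposure of 0.315, so 73.0% of J left and J.G near 23.0%. That flask ends with J at 73.1% and J.G at 22.0%.

(All constants are invented; the flask was simulated.)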